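## The problem

Compound 33 is the 6α-angelate of a sclareol-type labdane: a trans-fused decalin (rings A and B) with quaternary carbons at C4 and C10, an equatorial oxygen at C6, a tertiary 8α-carbinol and a 9β side chain ending in a (13R) tertiary vinyl carbinol. Ring B carries five contiguous stereocentres (C5, C6, C8, C9, C10), and they depend on one another. Once the C10 methyl group (C20) is β it screens the β-face of ring B, so addition across C5=C6, protonation at C9 and epoxidation of C7=C8 can all be steered to the α-face. C10 must therefore be set first and with certainty, and it is also the hardest centre: a quaternary carbon bonded to C1, C5, C9 and a methyl group, with the second quaternary centre C4 two bonds away. C13 lies two methylene groups outside the ring, cannot be controlled from it, and needs reagent control of its own. Three groups limit the late chemistry. The angelate isomerises to the tiglate and is cleaved by hydride or base, so it goes on last; the tertiary allylic alcohol and the 8,13-diol ionise or close to cyclic ethers in acid; the terminal vinyl group forbids late hydrogenation. The feature that opens the structure is that ring A with C6 and C7 is a 1-vinylcyclohexene (C10=C5–C6=C7), while C17–C8–C9–C11 is a but-2-ynoyl unit. An oxygen placed temporarily on C1 can carry that unit as an ester, so that C7–C8 and C9–C10 form within one molecule, ring B and a five-membered lactone (C1–O–C11–C9–C10) close together, and the C1 carbinol passes its configuration to C10.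

## Retrosynthesis

**Ester last.** The C6–O acyl bond of 33 is cut to triol 30 and angelic acid 31. The Z-enoate would not survive hydride, strong base or fluoride, and only the secondary 6α-hydroxyl of 30 can be acylated, both other hydroxyls being tertiary. The forward step must acylate a hindered equatorial alcohol without Z-to-E isomerisation.

**C8 carbinol.** The C8–O bond and the C7–H bond are cut: triol 30 comes from silyl ether 29, and 29 from α-epoxide 28 of the Δ7 alkene 27. The nearest alternative, adding a methyl nucleophile to a C8 ketone, would attack from the open α-face and give the 8β-carbinol. Epoxidation from the α-face followed by hydride at C7 puts the oxygen where it is needed. The alkene 27 has one stereocentre fewer and no 8,13-diol.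

**C13.** The tertiary vinyl carbinol of 27 is traced to epoxy alcohol 25, through iodide 26, and 25 to the E-allylic alcohol 24. Adding a vinyl nucleophile to a 13-ketone would give both epimers, because the ring cannot reach C13. An asymmetric epoxidation of 24 fixes C13 by reagent control, and reductive opening of the derived iodide transposes the oxygen to C13 without breaking the C13–O bond. The forward steps must leave the ring alkene C7=C8 untouched.

**C12–C13 and C11–C12.** Alcohol 24 is cut at C12–C13 into the terminal alkene 21 and vinyl iodide 22 (hydroboration, then sp3–sp2 cross-coupling). The alkene geometry, which decides C13 in the epoxidation, is thus bought with 22 and not made by an olefination of a methyl ketone, which would give E/Z mixtures. Alkene 21 comes from aldehyde 20 by one-carbon olefination. This leaves C11 as the only side-chain carbon on the bicycle.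

**C9.** Aldehyde 20 (Δ7, 9α-H) is traced to the conjugated enal 18 (Δ8). The C9–H bond is formed by α-protonation of the dienolate of 18 on the face away from C20, which moves the double bond to C7=C8 where the later epoxidation needs it. C9 cannot be set while the lactone exists, because a lactone bridging C1 and C9 forces C11 onto the α-face.

**Temporary C1 oxygen.** Enal 18 comes from silyl ether 17, and 17 from diol 14 by radical deoxygenation at C1 (via 15 and 16). Diol 14 comes from lactone 13 by hydride reduction. These steps are the price of the tether. They are placed before C9 and C8 are set, so nothing sensitive is present.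

**C5 and C6.** Lactone 13 is the silyl ether of alcohol 12, and 12 comes from diene lactone 10 by syn hydroboration of C5=C6 from the α-face. This is done on 10 because there the second alkene, C8=C9, is tetrasubstituted and conjugated to the lactone carbonyl, so it does not compete.

**Key disconnection.** Lactone 10 is cut at C7–C8 and C9–C10 to ester 9. Two skeletal bonds, ring B, the lactone and the quaternary centre C10 form in one thermal step, and the only stereochemical input is the C1 carbinol. An intermolecular cycloaddition of the same diene would have neither facial control at C10 nor secure regiochemistry.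

**Precursor.** Ester 9 is cut at the ester bond to dienol 7 and but-2-ynoic acid 8. Dienol 7 comes from dienone 6 by catalytic enantioselective reduction, the only absolute stereocontrol needed for the ring system. Dienone 6 comes from enol ether 4 by addition of a vinylmetal reagent and hydrolysis, 4 from dione 3, and 3 from ketone 1 and acrylate 2 by Michael–Claisen annulation.

## Roads not taken

**Alternative 1:** The cut is C6–C7. In the forward key step the methyl group (C7) of a C8 ketone would add as its enolate to a C6 formyl group on C5, closing ring B under equilibrating conditions to hydroxy ketone A1. Merits: the side chain with C13 is already present, so no late side-chain work is needed, which is better than the five operations the chosen plan spends on C11 to C16. The 6α-hydroxyl is set thermodynamically, and C5 and C9 can equilibrate to the all-equatorial arrangement. Weak points: the aldol does nothing for C10, which must already exist next to C9 and C5 in the open precursor, and that is the hard part of the molecule. A1 is a β-hydroxy ketone and can dehydrate or revert under the conditions that form it. C17 must still be added to the C8 ketone, and a methyl nucleophile would enter from the α-face and give the wrong 8β-carbinol, so a detour through an exocyclic alkene would be needed. The chosen plan is longer, but it makes C10 with a tether that leaves no facial choice and sets C8 through an epoxide whose face is dictated by C20.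

**Alternative 2:** The cut is C9–C10, made by a [3,3] rearrangement. The silyl ketene acetal of a δ-lactone bearing a cyclohexenyl group on its alkoxy carbon would contract to acid A2, forming C9–C10 and the quaternary C10 while C6–O breaks. Merits: the C8 carbinol with its methyl group comes in with the lactone, so no late epoxide chemistry is needed. C5=C6 ends up where the chosen plan also has it. No auxiliary oxygen has to be removed, which saves about four steps. Weak points: the new bond must be made to a fully substituted alkene carbon flanked by the gem-dimethyl group, where ionisation of the allylic C–O bond competes. A2 is formed with the carboxyl α, so C9 must be inverted, and the enolate needed for that can expel the β-silyloxy group at C8. The chosen plan sets C9 before any oxygen is present at C8, so this conflict does not arise. It pays for that with the C1 deoxygenation.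

**Alternative 3:** The cuts are C1–C10 and C4–C5. A catalytic enantioselective Diels–Alder reaction of quinone A4 with diene A5 would give the cis-fused adduct A3, with C10 set and the C5 hydrogen β. Merits: this is the shortest entry to a decalin with C10 in place, from two cheap achiral compounds and a catalyst. C17, an oxygen at C6 and a C7=C8 alkene are already there. In step count to the bicycle it beats the chosen plan, which needs six steps. Weak points: A5 bears a cis methyl group on its reacting terminus and is a reluctant diene. The adduct needs epimerisation at C5 and hydrogenation of the ring-A alkene. C9 is a hindered ketone flanked by C10, so attaching C11 there and then removing the oxygen with the right C9 configuration would take several uncertain steps. The chosen plan already has C11 bonded to C9 when the ring is formed, with the oxidation level needed for the C9 protonation.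

Key step: step 6

Remark on numbering: labdane numbering is used for all bicyclic compounds (ring A = C1–C5, C10; ring B = C5–C10; C11 on C9; C17 = methyl on C8; C18/C19 = methyls on C4; C20 = methyl on C10). β is the face of C20. "Pentanorlabdane" means the 12,13,14,15,16-pentanor skeleton and "tetranorlabdane" the 13,14,15,16-tetranor skeleton. Unless stated, C20 is β, H5 is α and, where C9 is sp3, H9 is α.

Assumption: vinyl iodide 22 and D-(−)-diisopropyl tartrate are treated as purchasable reagents.

## Route

Step 1
Reactants: 1 2-methylpentan-3-one; 2 methyl acrylate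
Product: 3 2,4,4-trimethylcyclohexane-1,3-dione
Conditions: KOt-Bu, THF, 0 → 65 °C; then 2 M HCl
Reagents that add atoms: none
Why: Michael addition of the ketone enolate to the acrylate followed by intramolecular Claisen condensation; only the 2,4,4-trimethyl dione keeps an acidic hydrogen between the carbonyl groups, so its enolate is the thermodynamic sink and the 2,2,4-isomer should revert by retro-Claisen cleavage.

Step 2
Reactants: 3 2,4,4-trimethylcyclohexane-1,3-dione
Product: 4 3-isobutoxy-2,6,6-trimethylcyclohex-2-en-1-one
Conditions: i-BuOH, TsOH·H2O (cat.), toluene, reflux, Dean–Stark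
Reagents that add atoms: 2-methylpropan-1-ol, CC(C)CO
Why: Acid-catalysed enol etherification of a cyclic 1,3-dione; the alcohol should add at the carbonyl remote from the gem-dimethyl group, leaving the neopentyl ketone free as the later transposition requires, and the minor regioisomer is removed by chromatography.

Step 3
Reactants: 4 3-isobutoxy-2,6,6-trimethylcyclohex-2-en-1-one
Product: 6 2,4,4-trimethyl-3-vinylcyclohex-2-en-1-one, via tertiary allylic alcohol 5 (not isolated)
Conditions: CH2=CHMgBr, CeCl3, THF, −78 → 0 °C; then 1 M HCl, rt
Reagents that add atoms: vinylmagnesium bromide, C=C[Mg]Br; water, O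
Why: Stork–Danheiser alkylative carbonyl transposition: 1,2-addition of the vinyl group to the vinylogous ester carbonyl, then acid-induced loss of water and hydrolysis of the enol ether give the 3-vinyl enone; CeCl3 should suppress enolisation at the hindered ketone.

Step 4
Reactants: 6 2,4,4-trimethyl-3-vinylcyclohex-2-en-1-one
Product: 7 (1S)-2,4,4-trimethyl-3-vinylcyclohex-2-en-1-ol
Conditions: (R)-1-methyl-3,3-diphenyltetrahydro-1H,3H-pyrrolo[1,2-c][1,3,2]oxazaborole (15 mol %), catecholborane, toluene, −78 °C; aq. NaOH work-up
Reagents that add atoms: none
Why: Corey–Bakshi–Shibata reduction; the 2-methylalkenyl arm acts as the large group and the ring CH2 as the small one, so the (R)-catalyst should deliver hydride to give the (S)-carbinol (labdane C1 with oxygen α), and catecholborane does not hydroborate the vinyl group at this temperature.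

Step 5
Reactants: 7 (1S)-2,4,4-trimethyl-3-vinylcyclohex-2-en-1-ol; 8 but-2-ynoic acid
Product: 9 (1S)-2,4,4-trimethyl-3-vinylcyclohex-2-en-1-yl but-2-ynoate
Conditions: DCC, DMAP (cat.), CH2Cl2, −20 → 0 °C
Reagents that add atoms: none
Why: Steglich esterification under neutral conditions that spare the easily ionised dienylic carbinol; the C–O bond at C1 is not touched, so its configuration is kept.

Step 6
Reactants: 9 (1S)-2,4,4-trimethyl-3-vinylcyclohex-2-en-1-yl but-2-ynoate
Product: 10 (1S,10S)-1α-hydroxypentanorlabda-5,8-dien-11-oic acid 11,1-lactone (tricyclic dienyl lactone)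
Conditions: toluene (0.01 M), BHT (cat.), sealed tube, 160 °C
Reagents that add atoms: none
Why: A thermal, concerted [4+2] cycloaddition joins the ring-A 1-vinylcyclohexene (C10=C5–C6=C7) and the tethered ynoate (C8≡C9), forming C7–C8 and C9–C10 in one event; the closest known reaction type is the intramolecular Diels–Alder reaction of dienyl alkynoates, which gives lactone-fused cyclohexa-1,4-dienes. Ring B closes as the six-membered cycloaddition ring, and the γ-lactone is the five-membered ring defined by the three-atom tether (C1, O, C11) between diene terminus C10 and dienophile carbon C9; this fused mode is the only one the tether length allows, which also fixes the regiochemistry (C9 to C10, C8 to C7). The only new stereocentre is C10: a five-membered ring fused to ring A must be cis, so the alkyne reaches C10 on the face that carries the C1 oxygen, and the (1S) carbinol gives (10S) with C20 on the opposite, β-face. The dienophile is an alkyne, so there is no endo/exo question and C8=C9 remains as the enoate needed later. The reaction needs the s-cis diene, which the C4 gem-dimethyl group and the C10 methyl group favour by destabilising the s-trans rotamer, and the less populated reactive ester rotamer, which the temperature supplies. High dilution suppresses intermolecular cycloaddition and BHT suppresses radical polymerisation of the ynoate.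

Step 7
Reactants: 10 (1S,10S)-1α-hydroxypentanorlabda-5,8-dien-11-oic acid 11,1-lactone
Product: 12 1α,6α-dihydroxypentanorlabd-8-en-11-oic acid 11,1-lactone (5α-H), via 6α-alkylborane 11 (not isolated)
Conditions: BH3·THF, THF, 0 °C → rt; then NaBO3·4H2O, THF/H2O, rt
Reagents that add atoms: sodium perborate, O[B-]1(O)OO[B-](O)(O)OO1.[Na+].[Na+]
Why: Hydroboration–oxidation; borane adds syn across the trisubstituted C5=C6 with boron at C6, from the α-face because the β-face is covered by C20 and the axial C4 methyl group, giving H5α (trans ring fusion) and the 6α-hydroxyl with retention at boron. The tetrasubstituted, carbonyl-conjugated C8=C9 and the lactone react much more slowly, and perborate oxidises without opening the lactone.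

Step 8
Reactants: 12 1α,6α-dihydroxypentanorlabd-8-en-11-oic acid 11,1-lactone
Product: 13 6α-(tert-butyldimethylsilyloxy)-1α-hydroxypentanorlabd-8-en-11-oic acid 11,1-lactone
Conditions: TBSOTf, 2,6-lutidine, CH2Cl2, 0 °C
Reagents that add atoms: tert-butyldimethylsilyl triflate, CC(C)(C)[Si](C)(C)OS(=O)(=O)C(F)(F)F
Why: Silylation of a hindered secondary alcohol with the silyl triflate; the ether should withstand the hydride, radical, base and peracid steps that follow and is removed by fluoride at the end.

Step 9
Reactants: 13 6α-(tert-butyldimethylsilyloxy)-1α-hydroxypentanorlabd-8-en-11-oic acid 11,1-lactone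
Product: 14 6α-(tert-butyldimethylsilyloxy)pentanorlabd-8-ene-1α,11-diol
Conditions: LiAlH4, THF, 0 °C → rt
Reagents that add atoms: none
Why: Hydride reduction of the lactone to the 1,4-diol; the tetrasubstituted C8=C9 is not reduced, C11 is freed as a primary allylic alcohol and the C1 hydroxyl is exposed for removal.

Step 10
Reactants: 14 6α-(tert-butyldimethylsilyloxy)pentanorlabd-8-ene-1α,11-diol
Product: 15 6α-(tert-butyldimethylsilyloxy)-11-(triethylsilyloxy)pentanorlabd-8-en-1α-ol
Conditions: TESCl, imidazole, CH2Cl2, −20 °C
Reagents that add atoms: chlorotriethylsilane, CC[Si](CC)(CC)Cl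
Why: Selective silylation of the primary allylic hydroxyl over the axial, neopentyl-type secondary hydroxyl at C1.

Step 11
Reactants: 15 6α-(tert-butyldimethylsilyloxy)-11-(triethylsilyloxy)pentanorlabd-8-en-1α-ol
Product: 16 O-[6α-(tert-butyldimethylsilyloxy)-11-(triethylsilyloxy)pentanorlabd-8-en-1α-yl] imidazole-1-carbothioate
Conditions: 1,1'-thiocarbonyldiimidazole, DMAP (cat.), toluene, 80 °C
Reagents that add atoms: 1,1'-thiocarbonyldiimidazole, S=C(n1ccnc1)n1ccnc1
Why: Thioacylation of the secondary alcohol (first half of the Barton–McCombie deoxygenation) under non-anionic conditions, which avoids the silyl migration from O11 to O1 that an alkoxide could trigger.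

Step 12
Reactants: 16 O-[6α-(tert-butyldimethylsilyloxy)-11-(triethylsilyloxy)pentanorlabd-8-en-1α-yl] imidazole-1-carbothioate
Product: 17 6α-(tert-butyldimethylsilyloxy)-11-(triethylsilyloxy)pentanorlabd-8-ene
Conditions: Bu3SnH (0.5 M), AIBN (cat.), toluene, 110 °C
Reagents that add atoms: none
Why: Barton–McCombie deoxygenation; the secondary C1 radical is reduced by the stannane, and a 1,2-vinyl shift is disfavoured because the C1–C10 bond lies near the nodal plane of the C8=C9 π bond and the stannane concentration is high. C10 stays a stereocentre and is not touched.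

Step 13
Reactants: 17 6α-(tert-butyldimethylsilyloxy)-11-(triethylsilyloxy)pentanorlabd-8-ene
Product: 18 6α-(tert-butyldimethylsilyloxy)pentanorlabd-8-en-11-al
Conditions: (COCl)2, DMSO, CH2Cl2, −78 → −40 °C; then Et3N, −78 °C → rt
Reagents that add atoms: none
Why: Swern oxidation applied directly to a primary triethylsilyl ether; the chlorosulfonium reagent cleaves the primary silyl ether and oxidises the carbinol in one operation, while the secondary tert-butyldimethylsilyl ether is inert.

Step 14
Reactants: 18 6α-(tert-butyldimethylsilyloxy)pentanorlabd-8-en-11-al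
Product: 20 6α-(tert-butyldimethylsilyloxy)pentanorlabd-7-en-11-al (9α-H), via potassium dienolate 19 (not isolated)
Conditions: KOt-Bu, THF/t-BuOH, −20 → 0 °C; then inverse quench into AcOH/THF/H2O, −78 °C
Reagents that add atoms: none
Why: Deconjugation of an α,β-unsaturated carbonyl compound by kinetic α-protonation of its thermodynamic dienolate; the equilibrating alkoxide removes a γ-hydrogen at C7 to give the more substituted endocyclic dienolate, and acetic acid protonates C9 faster than C7. The proton enters anti to C20 (α-face), so C11 ends β. The pseudo-equatorial C6–O bond is poorly aligned with the dienolate π system, which should hold back β-elimination at this temperature.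

Step 15
Reactants: 20 6α-(tert-butyldimethylsilyloxy)pentanorlabd-7-en-11-al
Product: 21 6α-(tert-butyldimethylsilyloxy)-13,14,15,16-tetranorlabda-7,11-diene (9α-H)
Conditions: Ph3PCH3Br, KN(SiMe3)2, THF, 0 °C; then 20, −78 → 0 °C
Reagents that add atoms: methyltriphenylphosphonium bromide, C[P+](c1ccccc1)(c1ccccc1)c1ccccc1.[Br-]
Why: Wittig methylenation; at low temperature addition of the unstabilised ylide to the aldehyde should outrun enolisation at C9, so the C9 configuration and the position of C7=C8 are kept.

Step 16
Reactants: 21 6α-(tert-butyldimethylsilyloxy)-13,14,15,16-tetranorlabda-7,11-diene; 22 (E)-3-iodobut-2-en-1-ol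
Product: 24 (13E)-6α-(tert-butyldimethylsilyloxy)labda-7,13-dien-15-ol, via B-alkyl-9-borabicyclononane 23 (not isolated)
Conditions: 9-BBN, THF, rt → 50 °C; then 22, Pd(dppf)Cl2 (cat.), AsPh3, Cs2CO3, DMF/H2O, rt
Reagents that add atoms: none
Why: 9-BBN hydroborates the monosubstituted alkene at terminal C12 and leaves the hindered trisubstituted C7=C8 alone; B-alkyl Suzuki–Miyaura coupling then forms C12–C13 with retention of the E geometry of the vinyl iodide, and the free hydroxyl is tolerated.

Step 17
Reactants: 24 (13E)-6α-(tert-butyldimethylsilyloxy)labda-7,13-dien-15-ol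
Product: 25 (13R,14R)-13,14-epoxy-6α-(tert-butyldimethylsilyloxy)labd-7-en-15-ol
Conditions: Ti(Oi-Pr)4 (cat.), D-(−)-diisopropyl tartrate (cat.), t-BuOOH, 4 Å MS, CH2Cl2, −20 °C
Reagents that add atoms: tert-butyl hydroperoxide, CC(C)(C)OO
Why: Sharpless asymmetric epoxidation under reagent control; an E-3-methyl-2-alkenol of the geraniol type gives the (2S,3S)-epoxide with the L-(+)-tartrate, so the D-(−)-tartrate should give the (13R,14R)-epoxide here. The isolated C7=C8 is not epoxidised by this catalyst.

Step 18
Reactants: 25 (13R,14R)-13,14-epoxy-6α-(tert-butyldimethylsilyloxy)labd-7-en-15-ol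
Product: 27 (13R)-6α-(tert-butyldimethylsilyloxy)labda-7,14-dien-13-ol, via epoxy iodide 26 (not isolated)
Conditions: I2, PPh3, imidazole, THF, 0 °C; then Zn dust, AcOH, 0 °C → rt
Reagents that add atoms: none
Why: Appel-type iodination of the primary alcohol, then zinc-induced reductive β-elimination that opens the epoxide toward C15 and gives the transposed tertiary allylic alcohol; the C13–O bond is never broken, so C13 stays R.

Step 19
Reactants: 27 (13R)-6α-(tert-butyldimethylsilyloxy)labda-7,14-dien-13-ol
Product: 28 (13R)-7α,8α-epoxy-6α-(tert-butyldimethylsilyloxy)labd-14-en-13-ol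
Conditions: mCPBA, NaHCO3, CH2Cl2, 0 °C
Reagents that add atoms: 3-chloroperoxybenzoic acid, OOC(=O)c1cccc(Cl)c1
Why: Prilezhaev epoxidation; the trisubstituted C7=C8 is far more nucleophilic than the monosubstituted vinyl group, and the peracid should approach from the α-face because C20 and the axial C4 methyl group close the β-face. The buffer protects the tertiary allylic alcohol.

Step 20
Reactants: 28 (13R)-7α,8α-epoxy-6α-(tert-butyldimethylsilyloxy)labd-14-en-13-ol
Product: 29 (13R)-6α-(tert-butyldimethylsilyloxy)labd-14-ene-8α,13-diol
Conditions: LiAlH4, THF, 0 → 65 °C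
Reagents that add atoms: none
Why: Hydride opening of a trisubstituted epoxide at the less substituted carbon; attack at C7 from the β-face leaves the oxygen on C8 with its α-configuration, giving the equatorial 8α-carbinol with C17 axial.

Step 21
Reactants: 29 (13R)-6α-(tert-butyldimethylsilyloxy)labd-14-ene-8α,13-diol
Product: 30 (13R)-labd-14-ene-6α,8α,13-triol
Conditions: Bu4NF, THF, rt → 50 °C
Reagents that add atoms: none
Why: Fluoride cleavage of the silyl ether under non-acidic conditions, which the tertiary allylic alcohol and the 8,13-diol tolerate.

Step 22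
Reactants: 30 (13R)-labd-14-ene-6α,8α,13-triol; 31 angelic acid
Product: 33 (13R)-6α-angeloyloxylabd-14-ene-8α,13-diol (CNP0203829.1), via mixed anhydride 32 (not isolated)
Conditions: 31, 2,4,6-trichlorobenzoyl chloride, Et3N, toluene, rt; then 30, 80 °C
Reagents that add atoms: none
Why: Yamaguchi-type acylation through the mixed anhydride without a nucleophilic amine catalyst, which should avoid isomerisation of the angelate to the tiglate; only the secondary 6α-hydroxyl reacts, both other hydroxyls being tertiary.

## Compound list

1 | 2-methylpentan-3-one | CCC(=O)C(C)C | starting material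
2 | methyl acrylate | C=CC(=O)OC | starting material
3 | 2,4,4-trimethylcyclohexane-1,3-dione | CC1C(=O)CCC(C)(C)C1=O | intermediate
4 | 3-isobutoxy-2,6,6-trimethylcyclohex-2-en-1-one | CC1=C(OCC(C)C)CCC(C)(C)C1=O | intermediate
5 | 3-isobutoxy-2,6,6-trimethyl-1-vinylcyclohex-2-en-1-ol (racemic, not isolated) | C=CC1(O)C(C)=C(OCC(C)C)CCC1(C)C | intermediate
6 | 2,4,4-trimethyl-3-vinylcyclohex-2-en-1-one | C=CC1=C(C)C(=O)CCC1(C)C | intermediate
7 | (1S)-2,4,4-trimethyl-3-vinylcyclohex-2-en-1-ol | O[C@H]1CCC(C)(C)C(C=C)=C1C | intermediate
8 | but-2-ynoic acid | CC#CC(=O)O | starting material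
9 | (1S)-2,4,4-trimethyl-3-vinylcyclohex-2-en-1-yl but-2-ynoate | CC#CC(=O)O[C@H]1CCC(C)(C)C(C=C)=C1C | intermediate
10 | (1S,10S)-1α-hydroxypentanorlabda-5,8-dien-11-oic acid 11,1-lactone | CC1=C2C(=O)O[C@H]3CCC(C)(C)C(=CC1)[C@@]23C | intermediate
11 | 6α-boryl-5α-H adduct of 10, drawn as the monoalkylborane (not isolated) | CC1=C2C(=O)O[C@H]3CCC(C)(C)[C@H]([C@@H](B)C1)[C@@]23C | intermediate
12 | 1α,6α-dihydroxypentanorlabd-8-en-11-oic acid 11,1-lactone | CC1=C2C(=O)O[C@H]3CCC(C)(C)[C@H]([C@@H](O)C1)[C@@]23C | intermediate
13 | 6α-(tert-butyldimethylsilyloxy)-1α-hydroxypentanorlabd-8-en-11-oic acid 11,1-lactone | CC1=C2C(=O)O[C@H]3CCC(C)(C)[C@H]([C@@H](O[Si](C)(C)C(C)(C)C)C1)[C@@]23C | intermediate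
14 | 6α-(tert-butyldimethylsilyloxy)pentanorlabd-8-ene-1α,11-diol | CC1=C(CO)[C@@]2(C)[C@@H](O)CCC(C)(C)[C@@H]2[C@@H](O[Si](C)(C)C(C)(C)C)C1 | intermediate
15 | 6α-(tert-butyldimethylsilyloxy)-11-(triethylsilyloxy)pentanorlabd-8-en-1α-ol | CC1=C(CO[Si](CC)(CC)CC)[C@@]2(C)[C@@H](O)CCC(C)(C)[C@@H]2[C@@H](O[Si](C)(C)C(C)(C)C)C1 | intermediate
16 | O-[6α-(tert-butyldimethylsilyloxy)-11-(triethylsilyloxy)pentanorlabd-8-en-1α-yl] imidazole-1-carbothioate | CC1=C(CO[Si](CC)(CC)CC)[C@@]2(C)[C@@H](OC(=S)n3ccnc3)CCC(C)(C)[C@@H]2[C@@H](O[Si](C)(C)C(C)(C)C)C1 | intermediate
17 | 6α-(tert-butyldimethylsilyloxy)-11-(triethylsilyloxy)pentanorlabd-8-ene | CC1=C(CO[Si](CC)(CC)CC)[C@@]2(C)CCCC(C)(C)[C@@H]2[C@@H](O[Si](C)(C)C(C)(C)C)C1 | intermediate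
18 | 6α-(tert-butyldimethylsilyloxy)pentanorlabd-8-en-11-al | CC1=C(C=O)[C@@]2(C)CCCC(C)(C)[C@@H]2[C@@H](O[Si](C)(C)C(C)(C)C)C1 | intermediate
19 | potassium dienolate of 18 (C7=C8, C9=C11–OK; enolate geometry open; not isolated) | [K+].[O-]C=C1C(C)=C[C@H](O[Si](C)(C)C(C)(C)C)[C@H]2C(C)(C)CCC[C@]12C | intermediate
20 | 6α-(tert-butyldimethylsilyloxy)pentanorlabd-7-en-11-al (9α-H) | O=C[C@@H]1[C@@]2(C)CCCC(C)(C)[C@@H]2[C@@H](O[Si](C)(C)C(C)(C)C)C=C1C | intermediate
21 | 6α-(tert-butyldimethylsilyloxy)-13,14,15,16-tetranorlabda-7,11-diene | C=C[C@@H]1[C@@]2(C)CCCC(C)(C)[C@@H]2[C@@H](O[Si](C)(C)C(C)(C)C)C=C1C | intermediate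
22 | (E)-3-iodobut-2-en-1-ol | C/C(I)=C\CO | starting material
23 | 9-[6α-(tert-butyldimethylsilyloxy)tetranorlabd-7-en-12-yl]-9-borabicyclo[3.3.1]nonane (not isolated) | B1(CC[C@@H]3[C@@]4(C)CCCC(C)(C)[C@@H]4[C@@H](O[Si](C)(C)C(C)(C)C)C=C3C)C2CCCC1CCC2 | intermediate
24 | (13E)-6α-(tert-butyldimethylsilyloxy)labda-7,13-dien-15-ol | OC/C=C(\C)CC[C@@H]1[C@@]2(C)CCCC(C)(C)[C@@H]2[C@@H](O[Si](C)(C)C(C)(C)C)C=C1C | intermediate
25 | (13R,14R)-13,14-epoxy-6α-(tert-butyldimethylsilyloxy)labd-7-en-15-ol | OC[C@H]3O[C@]3(C)CC[C@@H]1[C@@]2(C)CCCC(C)(C)[C@@H]2[C@@H](O[Si](C)(C)C(C)(C)C)C=C1C | intermediate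
26 | (13R,14S)-13,14-epoxy-15-iodo-6α-(tert-butyldimethylsilyloxy)labd-7-ene (not isolated) | IC[C@H]3O[C@]3(C)CC[C@@H]1[C@@]2(C)CCCC(C)(C)[C@@H]2[C@@H](O[Si](C)(C)C(C)(C)C)C=C1C | intermediate
27 | (13R)-6α-(tert-butyldimethylsilyloxy)labda-7,14-dien-13-ol | C=C[C@](C)(O)CC[C@@H]1[C@@]2(C)CCCC(C)(C)[C@@H]2[C@@H](O[Si](C)(C)C(C)(C)C)C=C1C | intermediate
28 | (13R)-7α,8α-epoxy-6α-(tert-butyldimethylsilyloxy)labd-14-en-13-ol | C=C[C@](C)(O)CC[C@@H]1[C@@]2(C)CCCC(C)(C)[C@@H]2[C@@H](O[Si](C)(C)C(C)(C)C)[C@H]3O[C@@]13C | intermediate
29 | (13R)-6α-(tert-butyldimethylsilyloxy)labd-14-ene-8α,13-diol | C=C[C@](C)(O)CC[C@@H]1[C@@]2(C)CCCC(C)(C)[C@@H]2[C@@H](O[Si](C)(C)C(C)(C)C)C[C@@]1(C)O | intermediate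
30 | (13R)-labd-14-ene-6α,8α,13-triol | C=C[C@](C)(O)CC[C@@H]1[C@@]2(C)CCCC(C)(C)[C@@H]2[C@@H](O)C[C@@]1(C)O | intermediate
31 | angelic acid, (Z)-2-methylbut-2-enoic acid | C/C=C(/C)C(=O)O | starting material
32 | angelic 2,4,6-trichlorobenzoic anhydride (not isolated) | C/C=C(/C)C(=O)OC(=O)c1c(Cl)cc(Cl)cc1Cl | intermediate
33 | (13R)-6α-angeloyloxylabd-14-ene-8α,13-diol, CNP0203829.1 | C=C[C@](C)(O)CC[C@@H]1[C@@]2(C)CCCC(C)(C)[C@@H]2[C@@H](OC(=O)/C(C)=C\C)C[C@@]1(C)O | target

## Step count and least certain steps

Total step count: 22. Longest linear sequence: 22 steps (1 or 2 to 33); compounds 8, 22 and 31 enter as purchased building blocks.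

**Step 6 (key step).** The most likely failure is that cycloaddition is too slow at a temperature the ester survives. The unactivated ynoate and the poorly populated reactive ester rotamer slow the reaction, while the dienylic C1–O bond can ionise and eliminate but-2-ynoic acid on prolonged heating. The fallback keeps the disconnection but changes the dienophile. It sets out from 7, which would be esterified with 3-(p-tolylsulfonyl)propiolic acid to the sulfonylpropiolate F1. The strongly activated alkyne of F1 should cyclise near room temperature to the sulfonyl lactone F2. Me2CuLi would then replace the sulfonyl group by methyl through conjugate addition–elimination, returning to the route at 10.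

**Step 14.** Three processes can divert the dienolate: vinylogous β-elimination of the C6 silyloxy group, γ-deprotonation at the C17 methyl group in place of C7, and reconjugation during the quench. The fallback removes the leaving group before the base is applied. It sets out from 17, which would be desilylated with Bu4NF to the 6α,11-diol F3. MnO2 would oxidise only the allylic hydroxyl, giving the hydroxy enal F4. Deconjugation of F4 as its alkoxide dienolate, which cannot eliminate, would give the hydroxy aldehyde F5. Methylenation with excess ylide would give the dienol F6, and silylation with TBSOTf returns to the route at 21.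

**Step 15.** The basic ylide may enolise the aldehyde at C9, which is both α to the carbonyl and allylic, leading to epimerisation or return to the conjugated enal. The fallback is a two-stage Peterson olefination with a non-basic nucleophile. It sets out from 20, to which Me3SiCH2MgCl/CeCl3 would be added to give the β-hydroxysilane F7 as a mixture of C11 epimers. Elimination with KH gives the alkene and returns to the route at 21.

**Step 20.** Hydride attack at C7 is a diequatorial opening against the Fürst–Plattner preference and takes place next to the bulky silyl ether. It may therefore be slow, or be diverted to attack at C8 if aluminium species act as Lewis acids. The fallback sets out from 28. It would be opened at C7 with sodium phenylselenide (PhSeSePh, NaBH4, EtOH), a small and far stronger nucleophile without Lewis acidity, to give the 7β-phenylseleno-8α-ol F8. Bu3SnH/AIBN would then replace selenium by hydrogen and return to the route at 29.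

**Step 13.** Cleavage of the primary silyl ether by the chlorosulfonium reagent may be incomplete, or the allylic alkoxysulfonium ion may be displaced by chloride. The fallback separates the two events. It sets out from 17, from which the primary silyl ether would be removed with PPTS in MeOH to give the allylic alcohol F9. MnO2 would then oxidise F9 and return to the route at 18.

## Further compounds

F1 | step 6 | (1S)-2,4,4-trimethyl-3-vinylcyclohex-2-en-1-yl 3-(p-tolylsulfonyl)propiolate | Cc1ccc(cc1)S(=O)(=O)C#CC(=O)O[C@H]1CCC(C)(C)C(C=C)=C1C
F2 | step 6 | (1S,10S)-1α-hydroxy-8-(p-tolylsulfonyl)-17-norpentanorlabda-5,8-dien-11-oic acid 11,1-lactone | Cc1ccc(cc1)S(=O)(=O)C1=C2C(=O)O[C@H]3CCC(C)(C)C(=CC1)[C@@]23C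
F3 | step 14 | pentanorlabd-8-ene-6α,11-diol | CC1=C(CO)[C@@]2(C)CCCC(C)(C)[C@@H]2[C@@H](O)C1
F4 | step 14 | 6α-hydroxypentanorlabd-8-en-11-al | CC1=C(C=O)[C@@]2(C)CCCC(C)(C)[C@@H]2[C@@H](O)C1
F5 | step 14 | 6α-hydroxypentanorlabd-7-en-11-al (9α-H) | O=C[C@@H]1[C@@]2(C)CCCC(C)(C)[C@@H]2[C@@H](O)C=C1C
F6 | step 14 | 13,14,15,16-tetranorlabda-7,11-dien-6α-ol | C=C[C@@H]1[C@@]2(C)CCCC(C)(C)[C@@H]2[C@@H](O)C=C1C
F7 | step 15 | 6α-(tert-butyldimethylsilyloxy)-12-(trimethylsilyl)tetranorlabd-7-en-11-ol (C11 epimers) | C[Si](C)(C)CC(O)[C@@H]1[C@@]2(C)CCCC(C)(C)[C@@H]2[C@@H](O[Si](C)(C)C(C)(C)C)C=C1C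
F8 | step 20 | (13R)-6α-(tert-butyldimethylsilyloxy)-7β-(phenylselanyl)labd-14-ene-8α,13-diol | C=C[C@](C)(O)CC[C@@H]1[C@@]2(C)CCCC(C)(C)[C@@H]2[C@@H](O[Si](C)(C)C(C)(C)C)[C@H]([Se]c3ccccc3)[C@@]1(C)O
F9 | step 13 | 6α-(tert-butyldimethylsilyloxy)pentanorlabd-8-en-11-ol | CC1=C(CO)[C@@]2(C)CCCC(C)(C)[C@@H]2[C@@H](O[Si](C)(C)C(C)(C)C)C1
A1 | alternative 1 | 6α-hydroxy-17-nor-8-oxolabd-14-ene 13-triethylsilyl ether | C=C[C@](C)(O[Si](CC)(CC)CC)CC[C@@H]1[C@@]2(C)CCCC(C)(C)[C@@H]2[C@@H](O)CC1=O
A2 | alternative 2 | 9-epi-8α-(triethylsilyloxy)pentanorlabd-5-en-11-oic acid (carboxyl α) | OC(=O)[C@H]1[C@@]2(C)CCCC(C)(C)C2=CC[C@@]1(C)O[Si](CC)(CC)CC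
A3 | alternative 3 | cis-fused quinone Diels–Alder adduct (C10 quaternary, 5β-H) | O=C1[C@@]2(C)CC=CC(C)(C)[C@H]2C(=O)C=C1C
A4 | alternative 3 | 2,6-dimethyl-1,4-benzoquinone | CC1=CC(=O)C=C(C)C1=O
A5 | alternative 3 | 4-methylpenta-1,3-diene | C=CC=C(C)C
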